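A direct plan would make methyl 4-oxoheptadecanoate A1 by a Stetter addition, saponify it to 4-oxoheptadecanoic acid A2, join A2 to 3-(4-pivaloyloxyphenyl)propanoic acid A3 by mixed Kolbe electrolysis to give 4-(5-oxooctadecyl)phenyl pivalate A4, and free the phenol by hydrolysis. Its weakest steps would be:
- the anodic cross-coupling, since two primary radicals would pair statistically and homodimers would consume material;
- the Stetter addition, since an enolisable aliphatic aldehyde would divert to acyloin and aldol products;
- the acylation and later hydrolysis at the phenol oxygen, two operations that would form no bond of the skeleton.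

The route rests on a reconnection: C1 to C5 of the tether, that is the aryl-bearing carbon, the three methylenes behind it and the carbonyl carbon, are the five ring carbons of cyclopentanone. The key step, β-scission of the tertiary cyclopentyloxy radical of 1-tridecylcyclopentan-1-ol, opens that ring and in one operation sets the C5 ketone and an iodide at C1 of the four-methylene tether, without any regiochemical choice. A nickel-catalysed cross-electrophile coupling with unprotected 4-iodophenol then forms the aryl–C1 bond. No statistical radical pairing, no acyl-anion catalysis and no step at the phenol oxygen would remain.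

Key step: step 2

Remark: the target has no stereocentre and no stereogenic double bond, so no step has to control configuration. Atom numbers follow the name 1-(4-hydroxyphenyl)octadecan-5-one, C1 being the benzylic carbon.

Step 1
Reactants: 1 1-bromotridecane; 2 cyclopentanone
Product: 4 1-tridecylcyclopentan-1-ol, via tridecylmagnesium bromide 3 (not isolated)
Conditions: (a) Mg turnings (1.2 equiv), THF, 40–50 °C; (b) added to 2 (0.9 equiv) and LaCl3·2LiCl (0.3 equiv) in THF, 0 °C to rt; sat. aq. NH4Cl
Reagents that add atoms: none
Why: Grignard formation and 1,2-addition to the ketone, in which LaCl3·2LiCl activates the carbonyl and tempers the basicity of the alkyl nucleophile, so that enolisation and self-aldol condensation of cyclopentanone should be held back; the carbinol carbon carries two identical ring arms and is not a stereocentre.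

Step 2
Reactants: 4 1-tridecylcyclopentan-1-ol
Product: 6 1-iodooctadecan-5-one, via 1-tridecylcyclopentyl hypoiodite 5 (not isolated)
Conditions: PhI(OAc)2 (1.2 equiv), I2 (1.0 equiv), CH2Cl2, visible light (tungsten lamp), 25 °C; aq. Na2S2O3 wash
Reagents that add atoms: iodine, II
Why: PhI(OAc)2 and I2 give acetyl hypoiodite, which converts the tertiary alcohol into hypoiodite 5; visible light cleaves its weak O–I bond to the 1-tridecylcyclopentyloxy radical, which undergoes β-scission of a ring C–C bond to give the C5 ketone and a primary radical at C1 that takes an iodine atom from I2 or from 5 in a radical chain. The reaction type is the alkoxy-radical fragmentation of hypoiodites, the iodine counterpart of the rearrangement of tertiary cycloalkyl hypochlorites to ω-chloro ketones. No ring is closed, the cyclopentane ring is opened, and no stereocentre is formed. The step needs ring scission in preference to expulsion of the tridecyl chain and to 1,5-hydrogen transfer from that chain; release of cyclopentane ring strain together with formation of a dialkyl ketone should make ring opening the fastest of the three paths. The two ring bonds at the carbinol carbon are equivalent, so only one constitutional isomer can form. Iodine-atom transfer to the δ-keto radical should outrun its re-closure onto the carbonyl group.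

Step 3
Reactants: 6 1-iodooctadecan-5-one; 7 4-iodophenol
Product: 8 1-(4-hydroxyphenyl)octadecan-5-one (target)
Conditions: NiI2·xH2O (10 mol%), 4,4'-di-tert-butyl-2,2'-bipyridine (5 mol%), 1,2-bis(diphenylphosphino)benzene (5 mol%), pyridine (10 mol%), Mn powder (2 equiv), DMPU, 60 °C, 6 and 7 in equimolar amounts; then 1 M HCl
Reagents that add atoms: none
Why: In this nickel-catalysed reductive cross-electrophile coupling, zerovalent nickel inserts into the C(sp2)–I bond of 7, the primary C1 radical formed from 6 by iodine abstraction adds to the divalent arylnickel species, and reductive elimination from trivalent nickel forms the aryl–C1 bond while Mn returns nickel to the zerovalent state; cross-selectivity rests on the different activation modes of the two iodides, and as no basic organometallic reagent is present the free phenol and the ketone should survive.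

Compound list
1 | 1-bromotridecane | CCCCCCCCCCCCCBr | starting material
2 | cyclopentanone | O=C1CCCC1 | starting material
3 | tridecylmagnesium bromide | CCCCCCCCCCCCC[Mg]Br | intermediate
4 | 1-tridecylcyclopentan-1-ol | CCCCCCCCCCCCCC1(O)CCCC1 | intermediate
5 | 1-tridecylcyclopentyl hypoiodite | CCCCCCCCCCCCCC1(OI)CCCC1 | intermediate
6 | 1-iodooctadecan-5-one | CCCCCCCCCCCCCC(=O)CCCCI | intermediate
7 | 4-iodophenol | Oc1ccc(I)cc1 | starting material
8 | 1-(4-hydroxyphenyl)octadecan-5-one | CCCCCCCCCCCCCC(=O)CCCCc1ccc(O)cc1 | target

Total step count: 3. Longest linear sequence: 3.

Steps most likely to fail, in order of risk: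

1. Step 3. Cross-selectivity may be lost to homo-coupling of either iodide, the acidic phenol may promote hydrodehalogenation, or the keto iodide may re-close reductively onto its own carbonyl group. Fallback: setting out from 6, zinc insertion (Zn dust, LiCl, THF, 40 °C) would give (5-oxooctadecyl)zinc iodide F1. Its Negishi coupling with commercial (4-bromophenoxy)(tert-butyl)dimethylsilane (Pd(OAc)2, 2-dicyclohexylphosphino-2',6'-dimethoxybiphenyl, THF, 25–50 °C) would give 1-[4-(tert-butyldimethylsilyloxy)phenyl]octadecan-5-one F2. Desilylation with Bu4NF in THF would come back to the route at 8.

2. Step 2. Hydrogen transfer within the alkoxy radical (1,5-shift from the tridecyl chain) or expulsion of the tridecyl chain may compete with ring scission, and the ketone may be iodinated at its α-carbon by excess reagent. Fallback: setting out from 3, acylation with 5-bromopentanoyl chloride (Fe(acac)3 3 mol%, THF, −78 °C) would give 1-bromooctadecan-5-one F3. Finkelstein exchange (NaI, acetone, reflux) would come back to the route at 6.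

3. Step 1. The Grignard reagent may act as a base, so that cyclopentanone enolises and condenses with itself, and Wurtz coupling may occur while the reagent forms. Fallback: setting out from 2, Corey–Chaykovsky methylene transfer (Me3S(O)I, NaH, DMSO, rt) would give 1-oxaspiro[2.4]heptane F4. Copper-catalysed opening at its CH2 carbon with commercial dodecylmagnesium bromide (CuI 10 mol%, THF, −30 to 0 °C) would come back to the route at 4.

Further compounds
F1 | step 3 | (5-oxooctadecyl)zinc iodide | CCCCCCCCCCCCCC(=O)CCCC[Zn]I
F2 | step 3 | 1-[4-(tert-butyldimethylsilyloxy)phenyl]octadecan-5-one | CCCCCCCCCCCCCC(=O)CCCCc1ccc(O[Si](C)(C)C(C)(C)C)cc1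
F3 | step 2 | 1-bromooctadecan-5-one | CCCCCCCCCCCCCC(=O)CCCCBr
F4 | step 1 | 1-oxaspiro[2.4]heptane | C1CCC2(C1)CO2
A1 | direct plan | methyl 4-oxoheptadecanoate | CCCCCCCCCCCCCC(=O)CCC(=O)OC
A2 | direct plan | 4-oxoheptadecanoic acid | CCCCCCCCCCCCCC(=O)CCC(=O)O
A3 | direct plan | 3-(4-pivaloyloxyphenyl)propanoic acid | CC(C)(C)C(=O)Oc1ccc(CCC(=O)O)cc1
A4 | direct plan | 4-(5-oxooctadecyl)phenyl pivalate | CCCCCCCCCCCCCC(=O)CCCCc1ccc(OC(=O)C(C)(C)C)cc1
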